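**Assumptions:** 7-octyn-1-ol, 5-bromo-1-pentene, syringaldehyde and 3,5-dibromoanisole are commercial. The target's carbinol is (R): the SMILES gives O > aryl > CH2 priorities, and @ with the order Ar, H, O, CH2 corresponds to R. (+)-DAIB is assumed to give the (R)-carbinol, because (−)-DAIB gives (S)-1-arylalkanols and the priority pattern here is the same.

## Retrosynthesis

1. The target comes from its tri-O-methyl ether (10) by global aryl-methyl-ether cleavage. Thiolate is used because H2 would reduce the alkene and BBr3 could ionise the benzylic alcohol.
2. **Key bold disconnection:** the 22-membered ring is closed at the C1–C2 bond, which is also the stereocentre. A primary alkylzinc generated from a terminal iodide adds intramolecularly to the ring-B aryl aldehyde under chiral amino-alcohol catalysis. This is an Oppolzer/Noyori-type catalytic asymmetric macrocyclisation. It avoids RCM and avoids any separate ketone reduction.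
3. The iodo-aldehyde (9) comes from a B-alkyl Suzuki coupling of aryl bromide 7 with dienol 4. The E-alkene is installed beforehand by Na/NH3 reduction of alkyne 3, which is made from 7-octyn-1-ol and 5-bromo-1-pentene.
4. Diaryl ether 7 comes from Ullmann coupling of syringaldehyde with 3,5-dibromoanisole.
5. Order of bond formation: the diaryl ether is made first (step 3) and the macrocycle last (step 6). Both benzene rings are purchased.

## Forward synthesis

**Step 1**
Reactants: 1 (7-octyn-1-ol) and 2 (5-bromo-1-pentene)
Product: 3, tridec-12-en-7-yn-1-ol
Conditions: n-BuLi (2.1 equiv), THF/HMPA 4:1, −20 → 25 °C, 12 h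
Reagents that add atoms: none (the bromide is a listed reactant)
Why: The alkynyl/alkoxide dianion is alkylated selectively at carbon by the primary bromide (acetylide SN2 alkylation), which sets the 5-carbon and 6-carbon arms around the future alkene.

**Step 2**
Reactants: 3
Product: 4, (7E)-trideca-7,12-dien-1-ol
Conditions: Na (6 equiv), NH3(l)/THF, −78 → −33 °C, 2 h; solid NH4Cl quench
Reagents that add atoms: none
Why: Dissolving-metal anti-hydrogenation of the internal alkyne gives the E-alkene, and the isolated terminal alkene and the alcohol survive.

**Step 3**
Reactants: 5 (syringaldehyde) and 6 (3,5-dibromoanisole, 3 equiv)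
Product: 7, 4-(3-bromo-5-methoxyphenoxy)-3,5-dimethoxybenzaldehyde
Conditions: CuI (10 mol%), picolinic acid (20 mol%), K3PO4 (2 equiv), DMSO, 90 °C, 24 h
Reagents that add atoms: none (the dibromide is a listed reactant)
Why: Ligand-accelerated Ullmann C–O coupling tolerates the hindered 2,6-dimethoxyphenol and the aldehyde, and excess dibromide suppresses double arylation.

**Step 4**
Reactants: 4 (1.5 equiv) and 7
Product: 8, 4-{3-[(6E)-13-hydroxytridec-6-en-1-yl]-5-methoxyphenoxy}-3,5-dimethoxybenzaldehyde
Conditions: 9-BBN-H (2.8 equiv relative to 1.0 equiv of 7), THF, 25 °C, 3 h; then 7, Pd(dppf)Cl2 (5 mol%), aq. K3PO4, 60 °C, 6 h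
Reagents that add atoms: none (the dienol is a listed reactant; boron is lost)
Why: 9-BBN consumes the O–H and hydroborates only the terminal alkene (9-BBN is sterically selective against the E-internal alkene), and the B-alkyl Suzuki–Miyaura coupling then forms the aryl–CH2 bond. The 9-BBN is slightly sub-stoichiometric to the diene so no B–H remains to reduce the aldehyde.

**Step 5**
Reactants: 8
Product: 9, 4-{3-[(6E)-13-iodotridec-6-en-1-yl]-5-methoxyphenoxy}-3,5-dimethoxybenzaldehyde
Conditions: I2 (1.3 equiv), PPh3 (1.3 equiv), imidazole (2 equiv), CH2Cl2, 0 → 25 °C, 2 h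
Reagents that add atoms: iodine, I2, SMILES `II` (PPh3 and imidazole leave no atoms in the product)
Why: Appel-type deoxy-iodination converts the primary alcohol to the iodide under neutral conditions, leaving the aldehyde and the E-alkene intact.

**Step 6**
Reactants: 9
Product: 10, (R,E)-tri-O-methyl derivative of the target (the 22-membered macrocycle)
Conditions: (i) Et2Zn (10 equiv), CuI (5 mol%), toluene (0.2 M), 25 °C, 16 h; (ii) evaporate to dryness (0.05 mbar, 25 °C) to remove Et2Zn and EtI; (iii) dilute in toluene to 2 mM with (+)-DAIB (20 mol%), 0 °C → 25 °C, 36 h (syringe-pump addition over 10 h); sat. aq. NH4Cl quench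
Reagents that add atoms: none (zinc, ethyl and DAIB leave no atoms; the new O–H hydrogen comes from work-up)
Why: Noyori-type amino-alcohol-catalysed dialkylzinc addition to an aromatic aldehyde, run intramolecularly at high dilution, closes the ring and sets the benzylic carbinol (R) in one step, with facial control from the (+)-DAIB–zinc alkoxide. Proposed new method: iodine–zinc exchange gives RZnEt, which loses Et2Zn under vacuum to give R2Zn, and this reagent is then added to a DAIB–zinc alkoxide that activates the tethered aldehyde through a Noyori anti-bicyclic transition state and delivers the alkyl group to one enantioface. Both alkyl groups of a R2Zn unit can each close a ring on their own aldehyde, so no dummy ligand is needed. The closest known reactions are Oppolzer's DAIB-catalysed macrocyclisation by alkenylzinc addition (muscone), Noyori's DAIB-catalysed dialkylzinc additions, and Knochel-type iodine–zinc exchange.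

**Step 7**
Reactants: 10
Product: 11, target
Conditions: NaSEt (10 equiv), DMF, 140 °C, 3 h; then 1 M HCl to pH 4
Reagents that add atoms: none (the ethyl and methyl groups leave as EtSMe)
Why: SN2 thiolate demethylation of all three aryl methyl ethers is non-acidic, so the benzylic stereocentre is not ionised and the E-alkene is not reduced or halogenated.

## Compound list

| No. | Name | SMILES | Role |
|---|---|---|---|
| 1 | 7-octyn-1-ol | `C#CCCCCCCO` | starting material |
| 2 | 5-bromo-1-pentene | `C=CCCCBr` | starting material |
| 3 | tridec-12-en-7-yn-1-ol | `C=CCCCC#CCCCCCCO` | intermediate |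
| 4 | (7E)-trideca-7,12-dien-1-ol | `C=CCCC/C=C/CCCCCCO` | intermediate |
| 5 | syringaldehyde (4-hydroxy-3,5-dimethoxybenzaldehyde) | `COc1cc(C=O)cc(OC)c1O` | starting material |
| 6 | 3,5-dibromoanisole | `COc1cc(Br)cc(Br)c1` | starting material |
| 7 | 4-(3-bromo-5-methoxyphenoxy)-3,5-dimethoxybenzaldehyde | `COc1cc(Br)cc(Oc2c(OC)cc(C=O)cc2OC)c1` | intermediate |
| 8 | 4-{3-[(6E)-13-hydroxytridec-6-en-1-yl]-5-methoxyphenoxy}-3,5-dimethoxybenzaldehyde | `COc1cc(CCCCC/C=C/CCCCCCO)cc(Oc2c(OC)cc(C=O)cc2OC)c1` | intermediate |
| 9 | 4-{3-[(6E)-13-iodotridec-6-en-1-yl]-5-methoxyphenoxy}-3,5-dimethoxybenzaldehyde | `COc1cc(CCCCC/C=C/CCCCCCI)cc(Oc2c(OC)cc(C=O)cc2OC)c1` | intermediate |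
| 10 | (R,E)-tri-O-methyl derivative of the target | `COc1cc2cc(c1)Oc1c(OC)cc(cc1OC)[C@H](O)CCCCCC/C=C/CCCCC2` | intermediate |
| 11 | target | `Oc1cc2cc(c1)Oc1c(O)cc(cc1O)[C@H](O)CCCCCC/C=C/CCCCC2` | target |

## Totals

Total steps: 7. Longest linear sequence: 6 (1 → 3 → 4 → 8 → 9 → 10 → 11).

## Three steps most likely to fail

1. **Step 6 (catalytic asymmetric alkylzinc macrocyclisation).** Ethylation by residual Et2Zn, oligomerisation, low ee or the wrong sense of induction are all possible.
   Fallback: drop the asymmetric ring closure and use the conventional route instead. Couple 7 with a hept-6-enyl-9-BBN unit and build an aryl ketone with a terminal alkene on the other arm. Reduce the ketone by Noyori transfer hydrogenation using the (R)-selective catalyst, then close the ring by RCM with a Grubbs-type catalyst.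
2. **Step 3 (Ullmann coupling of a hindered, electron-poor phenol with an unactivated aryl bromide).** Conversion may be low.
   Fallback: O-arylate syringaldehyde with a diaryliodonium salt, (3-bromo-5-methoxyphenyl)(mesityl)iodonium triflate, under Cu catalysis or metal-free basic conditions, which is insensitive to the 2,6-dimethoxy hindrance.
3. **Step 4 (B-alkyl Suzuki with a free aldehyde and alcohol present).** Aldehyde reduction by residual 9-BBN or alkylborane, or hydroboration of the internal alkene, may occur.
   Fallback: reverse the order. Run the hydroboration/Suzuki coupling on 3,5-dibromoanisole, where no aldehyde is present, and do the Ullmann coupling with syringaldehyde afterwards.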